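The target is a pyridine whose C2, C4 and C6 are CH, with an acceptor carbonyl on C3 and the decyl chain on C5. This meta acceptor/alkyl pattern is what the key step exploits: the ring is assembled by an inverse-electron-demand aza-Diels–Alder reaction between an ester-activated 1,2,3-triazine and the pyrrolidine enamine of dodecanal. In one operation the pyridine N1–C6 and C4–C5 bonds are made, dinitrogen and pyrrolidine are expelled, and the aromatic ring appears with the decyl group and an ester already meta to each other. The precursor pair is a symmetrical 5-ester triazine and a freshly made aldehyde enamine; the ester later becomes the nonyl ketone through a Weinreb amide.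

Key step: step 4

Remark: the target contains no stereocentre and no stereogenic double bond, so it is achiral; the route needs no stereocontrol and gives the one compound drawn.

Step 1
Reactants: 1 methyl 1H-pyrazole-4-carboxylate
Product: 3 methyl 1-amino-1H-pyrazole-4-carboxylate, via potassium pyrazolide 2 (not isolated)
Conditions: KOtBu (1.05 equiv), DMF, 0 °C; then Ph2P(O)ONH2 (1.2 equiv), 0 °C → rt
Reagents that add atoms: O-(diphenylphosphinyl)hydroxylamine, NOP(=O)(c1ccccc1)c1ccccc1
Why: Electrophilic N-amination, in which the ester-acidified pyrazole N–H is deprotonated and the pyrazolide displaces diphenylphosphinate at nitrogen; the two ring nitrogens of a 4-substituted pyrazole are equivalent, so only one N-amino isomer can form.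

Step 2
Reactants: 3 methyl 1-amino-1H-pyrazole-4-carboxylate
Product: 5 methyl 1,2,3-triazine-5-carboxylate, via N-nitrene 4 (not isolated)
Conditions: NaIO4 (2 equiv), CH2Cl2/H2O (two-phase), 0 °C → rt; product kept cold and used soon
Reagents that add atoms: none
Why: Oxidative ring expansion of an N-aminopyrazole, the standard entry to 5-substituted 1,2,3-triazines, in which periodate oxidises the N-amino group to an N-nitrene whose 1,2-shift inserts the exocyclic nitrogen into the ring, while the two-phase medium extracts the electron-poor triazine away from the oxidant.

Step 3
Reactants: 6 dodecanal; 7 pyrrolidine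
Product: 9 1-[(E)-dodec-1-en-1-yl]pyrrolidine, via hemiaminal 8 (not isolated)
Conditions: 6 added slowly to 7 (1.5 equiv), 4 Å MS, Et2O, 0 °C → rt; filter, evaporate excess 7; used crude at once
Reagents that add atoms: none
Why: Enamine condensation of an unbranched aldehyde with a secondary amine through the hemiaminal and the iminium ion, driven by the sieves, should give the conjugation-stabilised E enamine, whose geometry is of no consequence later.

Step 4
Reactants: 5 methyl 1,2,3-triazine-5-carboxylate; 9 1-[(E)-dodec-1-en-1-yl]pyrrolidine
Product: 12 methyl 5-decylpyridine-3-carboxylate (methyl 5-decylnicotinate), via bicyclic azo cycloadduct 10 (not isolated), via dihydropyridine aminal 11 (not isolated)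
Conditions: 5 (1.0 equiv) added to 9 (2.0 equiv), 4 Å MS, CHCl3, 0 °C → rt, then 45 °C
Reagents that add atoms: none
Why: The electron-rich enamine 9 and the electron-poor azadiene N1=C6–C5=C4 of 5 (LUMO lowered by the C5 ester) combine in an inverse-electron-demand [4+2] cycloaddition in which the decyl-bearing β-carbon of 9 bonds to triazine C4 and the pyrrolidine-bearing carbon bonds to N1, giving bridged adduct 10; cycloreversion of 10 expels dinitrogen to leave dihydropyridine 11, and β-elimination of pyrrolidine from 11 aromatises the ring to 12. The closest known reaction type is the aza-Diels–Alder pyridine synthesis from 1,2,3-triazines and ketone enamines, applied here to an aldehyde enamine. The pyridine ring is closed by intermolecular [4+2] annulation (four ring atoms from 5, two from 9), either concerted and asynchronous or stepwise with C–C bond formation first and 6-exo-trig attack of N1 on the iminium carbon. The sp3 carbons of 10 and 11 are transient and are flattened on aromatisation, so no stereocentre has to be controlled and the enamine geometry is irrelevant. The step needs regioselectivity (decyl meta to the ester) and addition across C4/N1 and not C5/N2: C4 and C6 of 5 are equivalent by symmetry, the nucleophilic enamine carbon is matched with the electrophilic ring carbon and not with nitrogen, and the C5 ester reinforces that polarisation.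

Step 5
Reactants: 12 methyl 5-decylpyridine-3-carboxylate
Product: 13 5-decyl-N-methoxy-N-methylpyridine-3-carboxamide
Conditions: MeNH(OMe)·HCl (1.5 equiv), i-PrMgCl (3.0 equiv, added slowly), THF, −20 °C → 0 °C; sat. aq. NH4Cl
Reagents that add atoms: N,O-dimethylhydroxylamine hydrochloride, CNOC.Cl
Why: Direct ester-to-Weinreb-amide aminolysis, in which isopropylmagnesium chloride deprotonates the hydroxylamine salt faster than it adds to the ester and the resulting magnesium amide acylates cleanly at low temperature, leaving the pyridine ring and the alkyl chain untouched.

Step 6
Reactants: 13 5-decyl-N-methoxy-N-methylpyridine-3-carboxamide; 14 1-bromononane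
Product: 17 1-(5-decylpyridin-3-yl)decan-1-one, via nonylmagnesium bromide 15 (not isolated), via magnesium chelate 16 (not isolated)
Conditions: 14, Mg turnings, I2 (cat.), THF, reflux; the resulting 15 (1.5 equiv) added to 13, THF, 0 °C; sat. aq. NH4Cl
Reagents that add atoms: none
Why: Weinreb ketone synthesis, in which the Grignard reagent adds once to give a five-membered N-methoxy magnesium chelate that survives until the aqueous quench, so the ketone is released only on work-up and over-addition is excluded.

Compound list
1 | methyl 1H-pyrazole-4-carboxylate | COC(=O)c1cn[nH]c1 | starting material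
2 | potassium 4-(methoxycarbonyl)pyrazol-1-ide (not isolated) | COC(=O)c1cn[n-]c1.[K+] | intermediate
3 | methyl 1-amino-1H-pyrazole-4-carboxylate | COC(=O)c1cnn(N)c1 | intermediate
4 | methyl 1-nitrenopyrazole-4-carboxylate, the N-nitrene (1,1-diazene) of 3 (not isolated) | COC(=O)c1cnn([N])c1 | intermediate
5 | methyl 1,2,3-triazine-5-carboxylate | COC(=O)c1cnnnc1 | intermediate
6 | dodecanal | CCCCCCCCCCCC=O | starting material
7 | pyrrolidine | C1CCNC1 | starting material
8 | 1-(pyrrolidin-1-yl)dodecan-1-ol, hemiaminal (not isolated, racemic) | CCCCCCCCCCCC(O)N1CCCC1 | intermediate
9 | 1-[(E)-dodec-1-en-1-yl]pyrrolidine | CCCCCCCCCC/C=C/N1CCCC1 | intermediate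
10 | methyl 8-decyl-7-(pyrrolidin-1-yl)-1,2,3-triazabicyclo[2.2.2]octa-2,5-diene-5-carboxylate (not isolated, transient sp3 centres not defined) | C12N=NN(C=C1C(=O)OC)C(N3CCCC3)C2CCCCCCCCCC | intermediate
11 | methyl 5-decyl-6-(pyrrolidin-1-yl)-5,6-dihydropyridine-3-carboxylate (not isolated, transient sp3 centres not defined) | COC(=O)C1=CC(CCCCCCCCCC)C(N2CCCC2)N=C1 | intermediate
12 | methyl 5-decylpyridine-3-carboxylate (methyl 5-decylnicotinate) | CCCCCCCCCCc1cncc(C(=O)OC)c1 | intermediate
13 | 5-decyl-N-methoxy-N-methylpyridine-3-carboxamide | CCCCCCCCCCc1cncc(C(=O)N(C)OC)c1 | intermediate
14 | 1-bromononane | CCCCCCCCCBr | starting material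
15 | nonylmagnesium bromide (not isolated) | CCCCCCCCC[Mg]Br | intermediate
16 | bromomagnesium 1-(5-decylpyridin-3-yl)-1-[methoxy(methyl)amino]decan-1-olate, tetrahedral chelate (not isolated, racemic) | CCCCCCCCCC(O[Mg]Br)(N(C)OC)c1cncc(CCCCCCCCCC)c1 | intermediate
17 | 1-(5-decylpyridin-3-yl)decan-1-one | CCCCCCCCCCc1cncc(C(=O)CCCCCCCCC)c1 | target

Total step count: 6
Longest linear sequence: 5 steps (steps 1, 2, 4, 5, 6); step 3 is a one-step side branch that joins at step 4.

Steps most likely to fail

Step 4. The aldehyde enamine may be used up by self-condensation or hydrolysis before it cycloadds. Liberated pyrrolidine may open the electrophilic triazine by attack at C4. The sequence may also stall before pyrrolidine is eliminated. The fallback sets out from dodecanal 6 and comes back at 12, building the ring by condensation instead of cycloaddition. α-Methylenation of 6 (aqueous formaldehyde, catalytic pyrrolidine and propionic acid, i-PrOH, 45 °C) should give 2-methylidenedodecanal F1. Conjugate addition of ammonia to methyl propiolate in methanol should give methyl (Z)-3-aminoprop-2-enoate F2. Heating F1 with F2 in ethanol containing acetic acid should give methyl 5-decyl-1,4-dihydropyridine-3-carboxylate F3 by Michael addition and cyclocondensation (a Hantzsch-type [3+3] annulation). Activated MnO2 in CH2Cl2 should then aromatise F3 to 12. Either orientation of the annulation leads to the same 3,5-pattern, because the decyl group sits on the central carbon of the three-carbon unit.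

Step 3. Amine-catalysed self-aldol condensation of dodecanal may compete with enamine formation, and the enamine may hydrolyse back during concentration. The fallback sets out from pyrrolidine 7 and comes back at 9, with no aldehyde and no water involved. Anti-Markovnikov hydroamination of commercial dodec-1-yne (CCCCCCCCCCC#C) with 7, using a rhodium catalyst such as TpRh(C2H4)2/PPh3 in toluene at about 100 °C, should give the E enamine 9 directly. This fallback makes no new compound (F0).

Step 6. The Grignard reagent may add to the pyridine ring once magnesium coordinates the ring nitrogen. It may also act as a base and fragment the N-methoxy group with loss of formaldehyde. Both would consume the amide without giving ketone. The fallback sets out from 13 and comes back at 17, passing through the alcohol oxidation level. Reduction of 13 with DIBAL-H in THF at −78 °C should give 5-decylpyridine-3-carbaldehyde F4. Addition of 15 (prepared as in step 6) at −78 °C, where attack on the aldehyde is far faster than attack on the ring, should give racemic 1-(5-decylpyridin-3-yl)decan-1-ol F5. Dess–Martin periodinane in CH2Cl2 should oxidise F5 to 17.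

Further compounds
F1 | step 4 | 2-methylidenedodecanal | CCCCCCCCCCC(=C)C=O
F2 | step 4 | methyl (Z)-3-aminoprop-2-enoate | COC(=O)/C=C\N
F3 | step 4 | methyl 5-decyl-1,4-dihydropyridine-3-carboxylate | COC(=O)C1=CNC=C(CCCCCCCCCC)C1
F0 | step 3 | none | none
F4 | step 6 | 5-decylpyridine-3-carbaldehyde | CCCCCCCCCCc1cncc(C=O)c1
F5 | step 6 | 1-(5-decylpyridin-3-yl)decan-1-ol (racemic) | CCCCCCCCCCc1cncc(C(O)CCCCCCCCC)c1
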